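I reckon this flask in equivalents of nucleophile per equivalent of electrophile.

    electrophile + nucleophile → acid set free + target (k1 = 0.0451 L mol⁻¹ min⁻¹)
    nucleophile + acid set free ⇌ protonated nucleophile, settled at all times (K2 = 23300 L mol⁻¹)
    acid set free → by-product carried off (k3 = 5.48 × 10⁻⁴ min⁻¹)

electrophile 0.10 M; time 40 h

- the equivalents of nucleophile at which the part of the electrophile that has reacted at 40 h is just 70%

**Two extremes.** If nothing bound the acid set free, each electrophile reacted would cost one nucleophile, so this flask would need at least 0.700 equiv. If the acid stayed bound for the whole run, each would cost two: the nucleophile it consumes and the one its acid protonates. Two nucleophiles per electrophile reacted, times the part wanted, is the bill, 1.40 equiv. Nucleophile is then the limiting reagent.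

**Nearer the bill.** The equilibrium constant times the electrophile charge is 2330, far above one. So I expect the need close to the bill, and below it by the acid not held on nucleophile at the end, unbound or carried off, less the free nucleophile.

**The mean leak.** Late in the run, I take free nucleophile as small and steady. Each nucleophile the leak returns is then spent at the price of two. Balancing these at the wanted part gives free nucleophile near 7.80 × 10⁻⁴ M and a leak of 2.11 × 10⁻⁶ M min⁻¹. I replace the curve by that rate for the whole time, which returns 0.0507 equiv. This overstates the leak, since more free nucleophile holds the acid tighter early on. At the wanted part, unbound acid adds 0.0385 equiv and free nucleophile takes back 0.00780 equiv. So I put the gap below the bill at 0.0814 equiv, and I commit to a need between 1.32 equiv and 1.40 equiv.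

The forecast gives 1.36 equiv, with a range of 1.33 equiv to 1.39 equiv, reasoning that “the strongly bound acid ties up a second”.

**The check.** The flask needs 1.36 equiv, inside my bracket. That is 0.0400 equiv under the bill, less than my gap of 0.0814 equiv. In the simulated run where nothing binds the acid, the same charge faces a bill of half this one, 0.700 equiv, and the part of the electrophile reacted is 99.5%.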